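Take the substrate and intermediate A as one pool draining into target by the direct step with partner, and ask how much of that pool is left at the asked time.

substrate 0.098 M; partner 2.00 equiv (fed, over 50 min); capture agent 4.90 mM; time 15 h; the fed solution adds 0.20 times the starting volume

    substrate ⇌ intermediate A (K1 = 0.36, k1 = 0.25 /h)
    partner + intermediate A ⇌ intermediate B (K2 = 15 /M, k2 = 0.37 /M/h)
    substrate + partner → target (k3 = 1.9 /M/h)
    intermediate B ⇌ intermediate C (K4 = 0.96, k4 = 0.11 /h)
    intermediate B ⇌ intermediate D (K5 = 0.71, k5 = 2.1 /h)
    partner + intermediate D → side product (k6 = 0.088 /M/h)
    crystals ⇌ target, rate k7*(cs7 - [target]) while solid is left; crystals form when [target] > cs7 (cs7 = 38 mM, k7 = 6.2 /h)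
    capture agent + intermediate C → trapped intermediate (k8 = 2.5 /M/h)

* why nothing more happens at 15 h, or that something still does (all of the substrate has reacted / the partner has run out first / it is still moving / forward and back rates have come level)
* how much of the substrate has reacted by 15 h
* how much target there is at 15 h, in percent of the substrate charged
* how much intermediate A there is at 15 h, in percent of the substrate charged

- what is said of target includes crystals
- amounts are per litre of the starting volume; all of the dose is in the solution fed
- crystals is a solid; its amount is given per volume of the solution
- the reaction counts as stopped when no species that holds the substrate changes by six tenths of a point or more over the second half of the time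
- run time (flask): 15 h

- For the opposite of "still moving", no species holding the substrate may change by as much as the stopping margin in the notes between half time and the end, so I reckon the pool at both times.
- Substrate and intermediate A relax with a half-life of 0.734 h, shorter than the 1.9 h of substrate by the direct step alone at whole charges. So I hold the pool at its equilibrium split, 73.5% of it substrate.
- The forward half-life of intermediate A towards intermediate B is 9.6 h, longer than that, so I leave that step out.
- With partner charged at 2.00 equiv, substrate is the limiting reagent. After the feed one equivalent is 0.0817 M. In this reckoning each partner used removes one from the pool, so partner stays one equivalent above the pool.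
- The logarithm of partner over pool then climbs at a steady 0.114 /h. This slope, the direct step's constant times the substrate's share times the partner's excess, is the drain constant.
- Starting from 2.00 equiv, the part of the charge left in the pool is 1/(2·exp(drain constant × time) − 1). Counting from mid-feed, the clock reads 7.08 h at half time and 14.6 h at the end.
- That leaves 28.7% and then 10.5%. At the equilibrium split the substrate falls by 13 percentage points, outside the stopping margin, so I say it is still moving.
- My end split is 7.72% substrate and 2.78% intermediate A, which gives a conversion of 92.3%. The other 89.5% is shared by target and the species beyond intermediate A.
- The forecast says it is still moving, with 93% conversion, 85% target and 2.6% intermediate A, “leaving about a tenth unconverted and still reacting at 15 h”. Its conversion stands 0.69 points above mine.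
- In the flask it is still moving, with 93.1% conversion, 85.1% target and 2.94% intermediate A. Its pool falls from 26.9% at 7.50 h to 9.85% at 15.0 h, against the 10.5% reckoned for the end.
- Now take the neighbour charged with 0.039 M of substrate, at the same equivalents and time. One equivalent shrinks to 0.0325 M, so its drain constant is 0.0454 /h, lower than the flask's. The same formula and clock leave 34.7% in its pool. That neighbour ends with 23.7% substrate and 9.21% intermediate A, 32.9% together.

Its constants belong to no real substance; no experiment stands behind them.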